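Assumption: (1R,6S)-(−)-3-carene is bought as the enantiopure terpene; I have not confirmed that it is cheap, and the common (+)-enantiomer would give the mirror-image product.

Atom labels used below: C7′ = benzylic CH(isobutyl); terpene carbons a (ether carbon), b and c (CH2–CH2), d (quaternary C–CH3), e (ring-fusion CH), f and g (cyclopropane CH, f next to e), h (CMe2), i (CH2), j (CH–CH3). Rings: A arene, B oxepane, C cyclopentane, D cyclohexane, E cyclopropane.

**Retrosynthetic overview**
- Ring B is opened last-formed-first at the aryl ether C–O bond (phenol O to tertiary carbon a): a radical–polar crossover hydroaryloxylation of an a=b alkene.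
- The C7′–d bond comes from Giese addition of the tertiary radical at d (from an exocyclic methylene) to the quinone methide of diformylphloroglucinol and 3-methylbutanal.
- Ring C (cyclopentene) comes from ring-closing metathesis of a triene made by α-alkenylation and methylenation of a carane ketone.
- Rings D and E with f, g and j come from (−)-3-carene by hydroboration–oxidation; ring A is phloroglucinol.
- Order of ring formation: D/E (bought), C (metathesis), B (C–O closure).

**Route**

Step 1
Reactants: 1 (1R,6S)-(−)-3-carene
Product: 3 (1R,3S,6S)-3,7,7-trimethylbicyclo[4.1.0]heptan-4-one, via dicaranylborane 2 (not isolated)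
Conditions: BH3·THF (0.5 equiv), THF, 0 °C to rt; then Na2Cr2O7, H2SO4, H2O/Et2O, rt
Reagents that add atoms: sodium dichromate as chromic acid (source of the ketone oxygen), [Na+].[Na+].[O-][Cr](=O)(=O)O[Cr](=O)(=O)[O-]
Why: Brown hydroboration then two-phase chromic acid oxidation of the organoborane: borane adds syn from the face anti to the gem-dimethylcyclopropane with boron on the less substituted C4, so the C3 methyl (future j) ends cis to the cyclopropane, and the oxidation gives the ketone without epimerising C3.

Step 2
Reactants: 4 2,3-dibromopropene; 5 vinylmagnesium bromide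
Product: 6 2-bromopenta-1,4-diene
Conditions: CuI (5 mol%), THF, −10 °C to rt
Reagents that add atoms: none
Why: Copper-catalysed allylic substitution by the vinyl Grignard reagent (SN2 and SN2′ give the same product) leaves the vinylic bromide untouched.

Step 3
Reactants: 3 (1R,3S,6S)-3,7,7-trimethylbicyclo[4.1.0]heptan-4-one; 6 2-bromopenta-1,4-diene
Product: 9 3,7,7-trimethyl-5-(penta-1,4-dien-2-yl)bicyclo[4.1.0]heptan-4-one (3-methyl cis and 5-dienyl trans to the cyclopropane), via lithium enolate 7 (not isolated), via chlorozinc enolate 8 (not isolated)
Conditions: LiN(iPr)2, THF, −78 °C; ZnCl2, −78 to 0 °C; then 6, Pd(dba)2 (5 mol%), P(tBu)3 (10 mol%), THF, 25 °C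
Reagents that add atoms: none
Why: Kinetic deprotonation at the less substituted α-CH2 (C5, future e), transmetalation to the less basic zinc enolate and palladium-catalysed Negishi-type α-alkenylation form the e–d bond on the face anti to the cyclopropane, without touching the epimerisable C3 centre.

Step 4
Reactants: 9 3,7,7-trimethyl-5-(penta-1,4-dien-2-yl)bicyclo[4.1.0]heptan-4-one
Product: 10 3,7,7-trimethyl-4-methylidene-5-(penta-1,4-dien-2-yl)bicyclo[4.1.0]heptane (configuration unchanged)
Conditions: Cp2TiMe2 (2 equiv), toluene, 65 °C, dark
Reagents that add atoms: dimethyltitanocene, C[Ti](C)(C1C=CC=C1)C1C=CC=C1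
Why: Petasis methylenation is non-basic, so the hindered, enolisable ketone becomes the exocyclic alkene without epimerisation or double-bond migration.

Step 5
Reactants: 10 3,7,7-trimethyl-4-methylidene-5-(penta-1,4-dien-2-yl)bicyclo[4.1.0]heptane
Product: 11 tricyclic diene (cyclopentene ring C fused to the carane across C4–C5; a=b double bond in ring C; exocyclic methylidene on d; e–H and j–CH3 cis to the cyclopropane)
Conditions: second-generation Grubbs catalyst (5 mol%), CH2Cl2, 40 °C
Reagents that add atoms: none
Why: Ring-closing metathesis between the terminal vinyl group and the methylidene on a is the only pairing that gives an unstrained ring, so it closes ring C as the trisubstituted a=b alkene and leaves the methylidene on d.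

Step 6
Reactants: 12 phloroglucinol
Product: 14 2,4,6-trihydroxybenzene-1,3-dicarbaldehyde, via bis(iminium) salt 13 (not isolated)
Conditions: POCl3 (2.5 equiv), DMF, dioxane, 0 °C to rt; then H2O, 50 °C
Reagents that add atoms: N,N-dimethylformamide, CN(C)C=O; water, O
Why: Double Vilsmeier–Haack formylation stops at the dialdehyde because each formyl group deactivates the ring, and hydrolysis of the bis(iminium) salt gives the known diformylphloroglucinol.

Step 7
Reactants: 11 tricyclic diene; 14 2,4,6-trihydroxybenzene-1,3-dicarbaldehyde; 15 3-methylbutanal
Product: 18 seco-phenol (2,4,6-trihydroxy-5-substituted benzene-1,3-dicarbaldehyde whose C7′ carries isobutyl and is bonded to d; d now C–CH3; a=b alkene intact), via Mannich base 16 (not isolated), via quinone methide 17 (not isolated)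
Conditions: 14, 15, morpholine (1.1 equiv), EtOH, 25 °C; then 11, Fe(acac)3 (30 mol%), PhSiH3 (2.5 equiv), EtOH/(CH2OH)2, 40 °C
Reagents that add atoms: none
Why: A Mannich (Betti) condensation stores the quinone methide, which is released slowly and trapped by the tertiary radical formed by iron-hydride hydrogen-atom transfer to the more accessible 1,1-disubstituted alkene (Giese-type reductive olefin coupling, precedented for enones and para-quinone methides); the radical is attacked on the convex face anti to the e–f bond (sets d), and C7′ is only weakly biased by a staggered approach with isobutyl next to the tied-back ring CH2 (estimated about 3:1, minor epimer removed by chromatography).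

Step 8
Reactants: 18 seco-phenol
Product: 19 CNP0202714.1 (target)
Conditions: Co(salen) complex C36H52CoN2O2 (5 mol%), N-fluoro-2,4,6-trimethylpyridinium tetrafluoroborate (2 equiv), PhSiH3 (1.5 equiv), PhCF3, 0 °C to rt
Reagents that add atoms: none
Why: Proposed new method: cobalt-hydride hydrogen-atom transfer to the a=b alkene gives the tertiary radical at a, which is captured by cobalt, oxidised by the N-fluoropyridinium salt to a tetravalent alkylcobalt and displaced by the ortho phenol OH in a bridging seven-membered closure, so no free cation forms next to the cyclopropylcarbinyl e–H (no hydride shift or cyclopropane opening) and oxygen can only reach the face of a syn to C7′ (sets a; both ortho OH groups are equivalent); the closest known reaction type is the Shigehisa Co(salen)/N-fluoropyridinium/silane Markovnikov hydroalkoxylation of unactivated alkenes, known for five- and six-membered ethers but not for a formyl-chelated phloroglucinol closing a bridged oxepane.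

**Compound list**

1 | (1R,6S)-(−)-3-carene | CC1=CC[C@H]2[C@@H](C1)C2(C)C | starting material
2 | bis(caran-4-yl)borane (boron trans, 3-methyl cis to the cyclopropane) | [BH]([C@H]1C[C@H]2[C@@H](C[C@@H]1C)C2(C)C)[C@H]1C[C@H]2[C@@H](C[C@@H]1C)C2(C)C | intermediate (not isolated)
3 | (1R,3S,6S)-3,7,7-trimethylbicyclo[4.1.0]heptan-4-one | C[C@H]1C[C@@H]2[C@H](CC1=O)C2(C)C | intermediate
4 | 2,3-dibromopropene | C=C(Br)CBr | starting material
5 | vinylmagnesium bromide | C=C[Mg]Br | starting material
6 | 2-bromopenta-1,4-diene | C=C(Br)CC=C | intermediate
7 | lithium enolate of 3 (C4=C5) | C[C@H]1C[C@@H]2[C@H](C=C1O[Li])C2(C)C | intermediate (not isolated)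
8 | chlorozinc enolate of 3 (C4=C5) | C[C@H]1C[C@@H]2[C@H](C=C1O[Zn]Cl)C2(C)C | intermediate (not isolated)
9 | 3,7,7-trimethyl-5-(penta-1,4-dien-2-yl)bicyclo[4.1.0]heptan-4-one (3-methyl cis, 5-dienyl trans to the cyclopropane) | C[C@H]1C[C@@H]2[C@H]([C@H](C(=C)CC=C)C1=O)C2(C)C | intermediate
10 | 3,7,7-trimethyl-4-methylidene-5-(penta-1,4-dien-2-yl)bicyclo[4.1.0]heptane (same configuration) | C[C@H]1C[C@@H]2[C@H]([C@H](C(=C)CC=C)C1=C)C2(C)C | intermediate
11 | tricyclic diene (ring C cyclopentene with a=b; exocyclic CH2 on d; e–H and j–CH3 cis to the cyclopropane) | C[C@H]1C[C@@H]2[C@H]([C@@H]3C(=C)CC=C13)C2(C)C | intermediate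
12 | phloroglucinol | Oc1cc(O)cc(O)c1 | starting material
13 | bis(dimethyliminium) dichloride of 14 | C[N+](C)=Cc1c(O)cc(O)c(C=[N+](C)C)c1O.[Cl-].[Cl-] | intermediate (not isolated)
14 | 2,4,6-trihydroxybenzene-1,3-dicarbaldehyde | O=Cc1c(O)cc(O)c(C=O)c1O | intermediate
15 | 3-methylbutanal | CC(C)CC=O | starting material
16 | 2,4,6-trihydroxy-5-[3-methyl-1-(morpholin-4-yl)butyl]benzene-1,3-dicarbaldehyde (racemic) | CC(C)CC(N1CCOCC1)c1c(O)c(C=O)c(O)c(C=O)c1O | intermediate (not isolated)
17 | quinone methide from 14 and 15 (6-(3-methylbutylidene)cyclohexadienone form) | CC(C)CC=C1C(=O)C(C=O)=C(O)C(C=O)=C1O | intermediate (not isolated)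
18 | seco-phenol (C7′ bonded to d; d–CH3 cis to the e–f bond; C7′ as in the target; a=b alkene) | CC(C)C[C@@H](c1c(O)c(C=O)c(O)c(C=O)c1O)[C@@]1(C)CC=C2[C@@H](C)C[C@@H]3[C@H]([C@H]12)C3(C)C | intermediate
19 | CNP0202714.1 (bridged benzoxepane; aryl ether O on a) | CC(C)C[C@H]1c2c(O)c(C=O)c(O)c(C=O)c2O[C@]23CC[C@@]1(C)[C@H]2[C@H]1[C@@H](C[C@@H]3C)C1(C)C | target

**Step count and risks**

Total steps: 8. Longest linear sequence: 6 (steps 1, 3, 4, 5, 7, 8).

Most likely to fail:

- **Step 8 (the proposed new C–O closure).** Risks are cobalt-mediated alkene isomerisation, silane attack on the aldehydes, and a slow bridged seven-membered closure. The fallback sets out from 18 and ends at 19. It is the classical Brønsted-acid Markovnikov cycloetherification of a phenol onto a trisubstituted alkene (TfOH 5 mol% or Amberlyst 15, CH2Cl2, −40 °C), which is known chemistry and makes no new compound (F0). Its own risk is a 1,2-hydride shift from e to the cation at a, giving the six-membered chroman isomer or cyclopropane opening, hence the low temperature.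

- **Step 7 (Giese addition to the quinone methide).** Risks are poor discrimination between the two alkenes of 11, a background hetero-Diels–Alder reaction of the quinone methide, iron chelation by the formylphenol, and low selectivity at C7′. The fallback sets out from 11 and comes back at 18. Mukaiyama hydration (Co(acac)2, O2, PhSiH3) of the exocyclic alkene gives the tertiary alcohol F3. Oxalyl chloride, then water, gives its hydrogen oxalate F4. Visible-light photoredox decarboxylation (Ir[dF(CF3)ppy]2(dtbbpy)PF6, CsF, blue light) then releases the same tertiary radical without any metal hydride, and it adds to quinone methide 17 set free from separately prepared Mannich base 16. This does not improve C7′ selectivity.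

- **Step 3 (α-alkenylation).** Risks are proton transfer between product and enolate, and migration of the new double bond into conjugation. The fallback sets out from 3 and comes back at 9. Lithium enolate 7 is quenched with N-bromosuccinimide to give 5-bromo-3,7,7-trimethylbicyclo[4.1.0]heptan-4-one F1 (bromine trans to the cyclopropane). F1 is then coupled under nickel catalysis (NiCl2·glyme, bipyridine ligand; stereoconvergent radical Negishi coupling of α-bromoketones) with (penta-1,4-dien-2-yl)zinc bromide F2, made from 6 and activated zinc. The ketone thus becomes the electrophile instead of the nucleophile, and the dienyl group again settles trans to the cyclopropane.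

Further compounds

F1 | step 3 | 5-bromo-3,7,7-trimethylbicyclo[4.1.0]heptan-4-one (3-methyl cis, bromine trans to the cyclopropane) | C[C@H]1C[C@@H]2[C@H]([C@H](Br)C1=O)C2(C)C
F2 | step 3 | (penta-1,4-dien-2-yl)zinc bromide | C=C([Zn]Br)CC=C
F3 | step 7 | tertiary alcohol from Markovnikov hydration of the exocyclic alkene of 11 (OH on d, convex face) | C[C@H]1C[C@@H]2[C@H]([C@@H]3[C@@](C)(O)CC=C13)C2(C)C
F4 | step 7 | hydrogen oxalate of F3 | C[C@H]1C[C@@H]2[C@H]([C@@H]3[C@@](C)(OC(=O)C(=O)O)CC=C13)C2(C)C
F0 | step 8 | none | none
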